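**Retrosynthetic overview**
- The strategy rests on one feature: O7 of the 8-linked flavone (ring A, next to C8) and O5 of the 6-linked flavone (ring A, next to C6) lie ortho and ortho' to the C8–C6 axis. One CH2 can therefore bridge them as a formaldehyde acetal in a seven-membered dibenzo-1,3-dioxepine, and that carbon is kept at the end as the only methyl ether (on O7).
- The dioxepine is disconnected at the C8–C6 biaryl bond to an acetal-tethered 8-iodoflavone/6-iodoflavone pair, which is closed by reductive coupling with zerovalent nickel.
- The acetal comes from the 7-O-chloromethyl ether of 5,4'-di-O-benzyl-8-iodoapigenin and the 5-OH of 7,4'-di-O-benzyl-6-iodoapigenin. Both halves derive from apigenin; the state of O5 places the iodine (alkylated O5 gives C8, free chelated 5-OH gives C6).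
- The methylthiomethyl precursor of the chloromethyl ether is installed only after iodination, because NIS attacks thioethers; O7 is held as a MOM ether until then.
- Ring order: both flavone cores are taken intact from apigenin. The only ring formed is the dioxepine (key step), and it is opened again in the next step by chelation-directed reductive cleavage.

Key step: step 9

Assumption: the target SMILES carries no descriptor for the C8–C6 axis, so the biaryl is made without control of axial configuration (racemic).

**Route**

Step 1
Reactants: 1 apigenin; 2 chloromethyl methyl ether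
Product: 3 7-O-(methoxymethyl)apigenin
Conditions: MOMCl (1.05 equiv), K2CO3 (1.05 equiv), DMF, 0 °C → rt
Reagents that add atoms: chloromethyl methyl ether, COCCl
Why: The 7-OH, para to the pyranone carbonyl, is the most acidic phenol of apigenin and the 5-OH is locked in a hydrogen bond to C4=O, so a Williamson-type alkylation with one equivalent of base and electrophile should take place at O7.

Step 2
Reactants: 3 7-O-(methoxymethyl)apigenin; 4 benzyl bromide
Product: 5 5,4'-di-O-benzyl-7-O-(methoxymethyl)apigenin
Conditions: BnBr (3 equiv), K2CO3 (4 equiv), Bu4NI (cat.), DMF, 70 °C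
Reagents that add atoms: benzyl bromide, BrCc1ccccc1
Why: Williamson benzylation under forcing conditions alkylates the 4'-OH and also the chelated 5-OH, while the MOM ether is stable to base.

Step 3
Reactants: 5 5,4'-di-O-benzyl-7-O-(methoxymethyl)apigenin; 6 N-iodosuccinimide
Product: 7 5,4'-di-O-benzyl-8-iodo-7-O-(methoxymethyl)apigenin
Conditions: NIS (1.1 equiv), CF3CO2H (0.2 equiv), MeCN–CH2Cl2, 0 °C → rt, dark
Reagents that add atoms: N-iodosuccinimide, O=C1CCC(=O)N1I
Why: Electrophilic aromatic iodination of a 5,7-dialkoxyflavone should go to C8, the more accessible of the two doubly activated positions of ring A once O5 is alkylated, and no sulfide is yet present to consume the iodinating agent.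

Step 4
Reactants: 7 5,4'-di-O-benzyl-8-iodo-7-O-(methoxymethyl)apigenin
Product: 8 5,4'-di-O-benzyl-8-iodoapigenin (free 7-OH)
Conditions: 2 M HCl, MeOH–THF, 40 °C
Reagents that add atoms: none
Why: Acid-catalysed transacetalisation to methanol removes the MOM group, and the benzyl ethers and the aryl iodide should be inert to dilute methanolic acid.

Step 5
Reactants: 8 5,4'-di-O-benzyl-8-iodoapigenin; 9 chloromethyl methyl sulfide
Product: 10 5,4'-di-O-benzyl-8-iodo-7-O-(methylthiomethyl)apigenin
Conditions: NaH (1.2 equiv), DMF, 0 °C; ClCH2SMe (1.5 equiv), NaI (cat.), 0 °C → rt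
Reagents that add atoms: chloromethyl methyl sulfide, CSCCl
Why: Williamson alkylation of the acidic, non-chelated 7-phenoxide with the chloride (activated in situ by Finkelstein exchange with NaI) gives the aryl methylthiomethyl ether.

Step 6
Reactants: 1 apigenin; 4 benzyl bromide
Product: 11 7,4'-di-O-benzylapigenin
Conditions: BnBr (2.2 equiv), K2CO3 (2.5 equiv), acetone–DMF, 50 °C
Reagents that add atoms: benzyl bromide, BrCc1ccccc1
Why: Under mild Williamson conditions only the 7-OH and 4'-OH react, because the 5-OH is deactivated by its hydrogen bond to the C4 carbonyl.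

Step 7
Reactants: 11 7,4'-di-O-benzylapigenin; 6 N-iodosuccinimide
Product: 12 7,4'-di-O-benzyl-6-iodoapigenin
Conditions: NIS (1.05 equiv), DMF, rt, dark
Reagents that add atoms: N-iodosuccinimide, O=C1CCC(=O)N1I
Why: Electrophilic aromatic iodination under neutral conditions should go ortho to the free, chelated 5-OH, that is to C6, which is the usual outcome for 5-hydroxy-7-alkoxyflavones.

Step 8
Reactants: 10 5,4'-di-O-benzyl-8-iodo-7-O-(methylthiomethyl)apigenin; 12 7,4'-di-O-benzyl-6-iodoapigenin
Product: 14 diiodo formaldehyde acetal joining O7 of 5,4'-di-O-benzyl-8-iodoapigenin to O5 of 7,4'-di-O-benzyl-6-iodoapigenin, via 7-O-chloromethyl ether 13 (not isolated)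
Conditions: SO2Cl2 (1.05 equiv), CH2Cl2, −20 → 0 °C, volatiles removed in vacuo; then sodium salt of 12 (NaH, DMF, 0 °C), 0 °C → rt
Reagents that add atoms: none
Why: S-Chlorination of the thioether and fragmentation of the chlorosulfonium ion gives the aryl chloromethyl ether, a highly reactive alpha-chloro ether that should O-alkylate even the hindered sodium 5-phenoxide in a Williamson reaction to give the unsymmetrical diaryl formal.

Step 9
Reactants: 14 diiodo formaldehyde acetal
Product: 15 tetra-O-benzyl biflavone with a CH2 bridge from O7 of the 8-linked unit to O5 of the 6-linked unit (dibenzo-1,3-dioxepine)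
Conditions: Ni(C8H12)2 (2.5 equiv), PPh3 (5 equiv), DMF, 55 °C, about 5 mM, argon
Reagents that add atoms: none
Why: Oxidative addition of one C–I bond to zerovalent nickel gives an arylnickel iodide; after one-electron reduction by further zerovalent nickel the aryl complex of monovalent nickel inserts into the second, tethered C–I bond, and the eight-membered diarylnickel ring (Ni, C8, C7, O7, CH2, O5, C5, C6) collapses by C–C reductive elimination. The closest known reaction type is the intramolecular Ullmann-type reductive coupling of two tethered aryl iodides with Ni(C8H12)2 and PPh3 in DMF, which is established for short tethers including methylene acetals. The seven-membered dioxepine is closed by this reductive elimination, a ring contraction at the metal and not a polar cyclisation, so no Baldwin-type constraint applies. No stereocentre is formed, and the bridged biaryl should arise as a racemic pair of twisted conformers. The step needs site selectivity and ring closure in preference to oligomerisation: the two iodine atoms leave C8 and C6 as the only carbons that can meet, the one-carbon bridge between the two ortho oxygens turns the tetra-ortho-substituted cross-coupling into a cyclisation and excludes homocoupling, and high dilution suppresses intermolecular coupling. Benzyl ethers, the formal and the pyranones should be inert to zerovalent nickel at this temperature.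

Step 10
Reactants: 15 methylene-bridged tetra-O-benzyl biflavone
Product: 16 tri-O-benzyl 7-O-methyl biflavone (8-linked unit: 5-OH, 7-OMe, 4'-OBn; 6-linked unit: 5-OH, 7-OBn, 4'-OBn)
Conditions: BCl3 (3 equiv), Et3SiH (6 equiv), CH2Cl2, −78 → −30 °C; aq. NaHCO3
Reagents that add atoms: none
Why: Proposed new method: BCl3 binds the C4 carbonyl of each flavone, and on the 6-linked unit the boron sits peri to O5, so the O5–CH2 bond of the formal should ionise (pushed by the lone pair of O7 of the 8-linked unit) to a six-membered O5–B–O4 chelate and an aryloxymethyl cation or chloromethyl ether on O7, which Et3SiH reduces by hydride transfer to the O7–CH3 ether; the same chelation removes the peri 5-O-benzyl group of the 8-linked unit as benzyl chloride, while the non-chelated O7–CH2 bond and the three other benzyl ethers should react more slowly at low temperature; the closest known reaction types are the chelation-controlled BCl3 cleavage of 5-alkoxyflavones and the Lewis acid/silane reductive opening of benzylidene acetals to ethers (ionic hydrogenation of an oxocarbenium ion).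

Step 11
Reactants: 16 tri-O-benzyl 7-O-methyl biflavone
Product: 17 7'-O-methylagathisflavone (target)
Conditions: H2 (1 atm), palladium on carbon (10% Pd/C), THF–MeOH, rt
Reagents that add atoms: none
Why: Catalytic hydrogenolysis cleaves the three aryl benzyl ethers, and the flavone C2=C3 bonds and the methyl ether should survive at atmospheric pressure.

**Compound list**
1 | apigenin (5,7,4'-trihydroxyflavone) | O=c1cc(-c2ccc(O)cc2)oc2cc(O)cc(O)c12 | starting material
2 | chloromethyl methyl ether | COCCl | starting material
3 | 7-O-(methoxymethyl)apigenin | O=c1cc(-c2ccc(O)cc2)oc2cc(OCOC)cc(O)c12 | intermediate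
4 | benzyl bromide | BrCc1ccccc1 | starting material
5 | 5,4'-di-O-benzyl-7-O-(methoxymethyl)apigenin | O=c1cc(-c2ccc(OCc3ccccc3)cc2)oc2cc(OCOC)cc(OCc3ccccc3)c12 | intermediate
6 | N-iodosuccinimide | O=C1CCC(=O)N1I | starting material
7 | 5,4'-di-O-benzyl-8-iodo-7-O-(methoxymethyl)apigenin | O=c1cc(-c2ccc(OCc3ccccc3)cc2)oc2c(I)c(OCOC)cc(OCc3ccccc3)c12 | intermediate
8 | 5,4'-di-O-benzyl-8-iodoapigenin (free 7-OH) | O=c1cc(-c2ccc(OCc3ccccc3)cc2)oc2c(I)c(O)cc(OCc3ccccc3)c12 | intermediate
9 | chloromethyl methyl sulfide | CSCCl | starting material
10 | 5,4'-di-O-benzyl-8-iodo-7-O-(methylthiomethyl)apigenin | O=c1cc(-c2ccc(OCc3ccccc3)cc2)oc2c(I)c(OCSC)cc(OCc3ccccc3)c12 | intermediate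
11 | 7,4'-di-O-benzylapigenin | O=c1cc(-c2ccc(OCc3ccccc3)cc2)oc2cc(OCc3ccccc3)cc(O)c12 | intermediate
12 | 7,4'-di-O-benzyl-6-iodoapigenin | O=c1cc(-c2ccc(OCc3ccccc3)cc2)oc2cc(OCc3ccccc3)c(I)c(O)c12 | intermediate
13 | 5,4'-di-O-benzyl-7-O-(chloromethyl)-8-iodoapigenin | O=c1cc(-c2ccc(OCc3ccccc3)cc2)oc2c(I)c(OCCl)cc(OCc3ccccc3)c12 | intermediate (not isolated)
14 | formaldehyde acetal joining O7 of 5,4'-di-O-benzyl-8-iodoapigenin to O5 of 7,4'-di-O-benzyl-6-iodoapigenin | Ic1c(OCc2ccccc2)cc2oc(-c3ccc(OCc4ccccc4)cc3)cc(=O)c2c1OCOc1cc(OCc2ccccc2)c2c(=O)cc(-c3ccc(OCc4ccccc4)cc3)oc2c1I | intermediate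
15 | tetra-O-benzyl biflavone with a CH2 bridge from O7 of the 8-linked unit to O5 of the 6-linked unit | C1Oc2cc(OCc3ccccc3)c3c(=O)cc(-c4ccc(OCc5ccccc5)cc4)oc3c2-c2c(OCc3ccccc3)cc3oc(-c4ccc(OCc5ccccc5)cc4)cc(=O)c3c2O1 | intermediate
16 | tri-O-benzyl 7-O-methyl biflavone (8-linked unit: 5-OH, 7-OMe, 4'-OBn; 6-linked unit: 5-OH, 7-OBn, 4'-OBn) | COc1cc(O)c2c(=O)cc(-c3ccc(OCc4ccccc4)cc3)oc2c1-c1c(OCc3ccccc3)cc2oc(-c3ccc(OCc4ccccc4)cc3)cc(=O)c2c1O | intermediate
17 | 7'-O-methylagathisflavone | COc1cc(O)c2c(=O)cc(-c3ccc(O)cc3)oc2c1-c1c(O)cc2oc(-c3ccc(O)cc3)cc(=O)c2c1O | target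

**Step count and risks**

Total step count: 11. Longest linear sequence: 9 (steps 1, 2, 3, 4, 5, 8, 9, 10, 11).

Steps most likely to fail:

1. Step 10 (labelled "Proposed new method:"). Several processes could divert it:
   - hydride transfer may not keep pace with the aryloxymethyl cation, so the bridge carbon is lost as formaldehyde on work-up or is passed to the neighbouring 7-benzyloxy oxygen or to an arene;
   - exchange between the silane and free BCl3 may give chloroboranes that reduce a pyranone;
   - the formal may ionise at the non-chelated oxygen.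

   Fallback with known chemistry, from 15 back to 16: 15 is treated with BCl3 alone (CH2Cl2, −78 °C) and worked up with water. The chloromethyl ether then hydrolyses and loses formaldehyde, giving the tri-O-benzyl triphenol with free 5-OH and 7-OH on the 8-linked unit and free 5-OH on the 6-linked unit F1. MeI (1.1 equiv) and K2CO3 in acetone then methylate only the non-chelated 7-OH, giving 16.

2. Step 9. Reductive elimination from the hindered diarylnickel may be slower than protodemetalation (hydrodeiodination) or intermolecular coupling, and zerovalent nickel may be held back by the electron-poor C2=C3 bonds. Fallback, from 14 back to 15: a Stille–Kelly coupling with Me3SnSnMe3 and catalytic Pd(PPh3)4 in dioxane at 100 °C. One C–I bond is first stannylated to the 8-trimethylstannyl 6-iodo acetal F2, which then closes the same ring by intramolecular Stille coupling under palladium catalysis, replacing the stoichiometric nickel-mediated reductive coupling.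

3. Step 8. The chloromethyl ether may hydrolyse, the chelated and iodine-flanked 5-phenoxide may be alkylated incompletely, and C6 of ring A may be sulfenylated or chlorinated by MeSCl or SO2Cl2. Fallback, from 12 and 8 back to 14, with the roles reversed so that the unhindered phenoxide is the nucleophile: 12 is alkylated at O5 with ClCH2SMe (NaH, NaI, DMF) to 7,4'-di-O-benzyl-6-iodo-5-O-(methylthiomethyl)apigenin F3. SO2Cl2 converts this to the 5-O-chloromethyl ether F4, which is treated with the potassium 7-phenoxide of 8 (K2CO3, DMF) to give 14.

**Further compounds**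
F1 | step 10 | tri-O-benzyl biflavone triphenol (8-linked unit: 5-OH, 7-OH, 4'-OBn; 6-linked unit: 5-OH, 7-OBn, 4'-OBn) | Oc1cc(O)c2c(=O)cc(-c3ccc(OCc4ccccc4)cc3)oc2c1-c1c(OCc3ccccc3)cc2oc(-c3ccc(OCc4ccccc4)cc3)cc(=O)c2c1O
F2 | step 9 | acetal 14 with the 8-iodo group of the 8-linked unit replaced by trimethylstannyl | Ic1c(OCc2ccccc2)cc2oc(-c3ccc(OCc4ccccc4)cc3)cc(=O)c2c1OCOc1cc(OCc2ccccc2)c2c(=O)cc(-c3ccc(OCc4ccccc4)cc3)oc2c1[Sn](C)(C)C
F3 | step 8 | 7,4'-di-O-benzyl-6-iodo-5-O-(methylthiomethyl)apigenin | O=c1cc(-c2ccc(OCc3ccccc3)cc2)oc2cc(OCc3ccccc3)c(I)c(OCSC)c12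
F4 | step 8 | 7,4'-di-O-benzyl-5-O-(chloromethyl)-6-iodoapigenin | O=c1cc(-c2ccc(OCc3ccccc3)cc2)oc2cc(OCc3ccccc3)c(I)c(OCCl)c12
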